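**Assumption:** flavan numbering is used throughout (O1, C2–C4, C4a, C5–C8, C8a; ring A = resorcinol ring, ring B = dimethoxyphenyl, ring C = pyran). Compounds 1, 2 and 12 are taken as catalogue materials, and the C2 descriptor stays R from 5 to 21 because the priority order O > aryl > CH2 > H never changes.

## The problem

The target is a (2R)-flavan: a dihydropyran (ring C) fused to a resorcinol (ring A), with a 3,5-dimethoxyphenyl group (ring B) at C2. Ring A is substituted at five of its six carbons: O1 at C8a, the C4 methylene at C4a, hydroxyls at C5 and C7, and prenyl at C6. Only C8 carries hydrogen, so any route from a phloroglucinol-type arene must tell C6 from C8, two positions of almost equal nucleophilicity. C2 is the only stereocenter, so nothing can relay to it and it must come from a reagent- or catalyst-controlled step. As a benzylic ether carbon it must then be kept away from hydrogenolysis, strong Lewis acids and short-wavelength light, although the meta-methoxy groups give a benzylic cation no extra stabilisation. The prenyl alkene between two phenols is the most delicate group: acid closes it onto O5 or O7 as a 2,2-dimethylchroman, and it rules out hydrogenation. The free resorcinol is also air-sensitive under base. The enabling feature is the sequence C5(OH)–C6(alkyl)–C7(O)–C8(H) set on the C4a–C8a bond, which can be read as a former enol ether C=C. A vinylketene built on a 3,4-dihydro-2H-pyran (ketene carbon → C5, its α-carbon → C8, pyran C6=C5 → C8a–C4a) plus a 1-siloxyalkyne (→ C6 and C7) gives exactly this pattern with no regiochemical choice.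

## Retrosynthesis

**21 ⇒ 20.** Only the O7–Si bond is cut. A triisopropylsilyl ether at O7 is what the ring-forming step delivers anyway, and fluoride removes it without acid, so the prenyl group next to two phenols is never exposed to conditions that would cyclise it.

**20 ⇒ 11 + 15.** Four ring A bonds are cut at once: C8–C8a, C7–C8, C5–C6 and C4a–C5. Diazoketone 11 carries ring C, ring B and the stereocenter; siloxyalkyne 15 carries the prenyl group and O7. Cutting the pyran instead (O1–C2, C2–C3 or C4–C4a) would leave a hexasubstituted arene whose 6- versus 8-prenyl pattern still has to be made. Here the pattern follows from the polarity of the two partners. The forward reaction must run under neutral conditions, tolerate a trisubstituted alkene and an enol ether, and leave C2 alone.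

**11 ⇒ 9.** The diazo group is traced to the methyl group of ketone 9 by detrifluoroacetylative diazo transfer. The neighbouring cut, acid chloride plus diazomethane, is the weaker choice for an unsaturated acyl system because of dipolar cycloaddition and HCl exposure of the enol ether. It is kept as a fallback.

**9 ⇒ 8 ⇒ 7.** The bond between pyran C6 and the acyl carbon is cut. Ketone 9 comes from Weinreb amide 8, and 8 from ketene acetal phosphate 7 by carbonylation. Direct metalation of a 2-aryl-dihydropyran at C6 is avoided because the position between the two methoxy groups of ring B would lithiate competitively.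

**7 ⇒ 6 ⇒ 4.** The enol phosphate is the O-trapped enolate of δ-lactone 6. The lactone C–O bond and the C2–H bond are then cut back to keto acid 4. This puts the single stereocenter on an aryl alkyl ketone, the best-served substrate class for asymmetric transfer hydrogenation. Lactonisation happens at the acyl carbon and cannot touch the new center.

**4 ⇒ 1 + 2.** The aryl–carbonyl bond is cut to the Grignard reagent of bromide 1 and anhydride 2. Friedel–Crafts acylation of 1,3-dimethoxybenzene would place the chain ortho/para to the methoxy groups, so the meta,meta pattern has to come from the bromide.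

**15 ⇒ 12.** The alkyne carbon next to the prenyl methylene is cut. Ester 12 supplies the other six carbons and a one-carbon ester-to-ynolate homologation adds the seventh, so 15 is one step from a catalogue ester.

## Roads not taken

**Alternative 1: gold-catalysed hydroarylation of a chiral propargyl ether.** The cut is C4–C4a. Propargyl aryl ether A1 would be treated with a cationic complex of monovalent gold such as Ph3PAuNTf2, and the arene carbon ortho to oxygen would attack the alkyne terminus to give 2H-chromene A2.
- Merits: the phenoxy ring of A1 is symmetric about its O–C4 axis, so the ring closure has no regiochemical choice. On that point it matches the chosen plan. The catalysis is mild and the pyran closes in one step.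
- Weak points: the stereocenter of A1 is benzylic and propargylic, so installing the aryl ether with clean inversion competes with ionisation and SN2′ attack. A2 is a 2-aryl-2H-chromene, a class that opens reversibly by 6π electrocyclic cleavage to a quinone-methide-type dienone, which erodes C2. The C3=C4 alkene must then be reduced in the presence of the prenyl alkene and an allylic, benzylic C–O bond. The two methoxymethyl ethers finally come off under acid, the condition the prenyl/phenol array tolerates least. The symmetric A-ring phenol also needs several protecting-group steps.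
- Comparison: step count is similar or slightly longer. The chosen plan sets C2 on a ketone, never places it next to unsaturation, needs no reduction after ring A exists, and deprotects with fluoride. In return it must accept a photochemical step on a little-tested diazoketone.

**Alternative 2: rhodium carbenoid C–H insertion forming C2–C3.** The cut is C2–C3. Diazoketone A3, an ortho-(3,5-dimethoxybenzyloxy) diazoacetophenone, would be decomposed by a chiral carboxylate of divalent rhodium such as Rh2(S-PTTL)4. The carbenoid would insert into the benzylic O–CH2 bond to give flavanone A4, setting C2 in the ring-forming event.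
- Merits: the stereocenter is created catalytically and late, and the aromatic chemistry leading to A3 is conventional.
- Weak points: the insertion is a 1,6-process. It competes with attack of the carbenoid on the ether oxygen, a five-membered-ring pathway that ends in a Stevens-type benzyl shift. Enantiocontrol with acceptor-only carbenoids at such positions is modest. A4 carries a C4 carbonyl the target lacks, so two further reductive steps are needed. These endanger the prenyl group, and C2 of a flavanone can epimerise by ring opening to the chalcone. A3 is a hexasubstituted arene whose 6-prenyl pattern must be secured first, and this is the central regiochemical problem.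
- Comparison: this road sets C2 later than the chosen plan, which is a real advantage in principle. The chosen plan sets C2 in its second step but with a highly reliable ketone reduction, carries it through conditions that cannot reach it, and solves the prenyl regiochemistry by mechanism.

**Alternative 3: asymmetric o-quinone methide–styrene oxa-Diels–Alder.** The cuts are O1–C2 and C3–C4. A chiral phosphoric acid would dehydrate o-hydroxybenzyl alcohol A5 to o-quinone methide A6, which would add 3,5-dimethoxystyrene A7 to give protected flavan A8.
- Merits: this is the shortest and most convergent road. Ring C and C2 arise in one catalytic step at the correct oxidation level, with no carbonyl to remove and no alkene to reduce. If it worked it would be clearly shorter than the chosen plan.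
- Weak points: A6 has an unsubstituted methide carbon, so it is hard to generate from a primary benzylic alcohol and prone to oligomerise. A7 has no hydrogen-bonding handle and its meta-methoxy groups do not activate the alkene, so enantiofacial control by the acid is the least secure element. The Brønsted-acid medium and the later acidic removal of two methoxymethyl ethers both threaten the prenyl/phenol array. A5 is again a regiodefined hexasubstituted arene that must be made first.
- Comparison: on step economy this road is better. The chosen plan offers dependable stereocontrol, unambiguous prenyl placement and fluoride-only deprotection, at the cost of a longer linear sequence.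

Key step: step 8

## Route

Step 1
Reactants: 1 1-bromo-3,5-dimethoxybenzene; 2 glutaric anhydride
Product: 4 5-(3,5-dimethoxyphenyl)-5-oxopentanoic acid, via arylmagnesium bromide 3 (not isolated)
Conditions: Mg, I2 (cat.), THF, reflux; then inverse addition to 2, THF, −78 → 0 °C; aq. HCl
Reagents that add atoms: magnesium, [Mg] (kept only in intermediate 3; product 4 holds none of it)
Why: Grignard formation and mono-addition to a cyclic anhydride; inverse addition at low temperature keeps the anhydride in excess, and the magnesium carboxylate formed deactivates the keto acid toward a second addition.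

Step 2
Reactants: 4 5-(3,5-dimethoxyphenyl)-5-oxopentanoic acid
Product: 6 (R)-6-(3,5-dimethoxyphenyl)tetrahydro-2H-pyran-2-one, via hydroxy acid 5 (not isolated)
Conditions: RuCl[(R,R)-TsDPEN](p-cymene) (1 mol %), HCO2H/Et3N (5:2), 40 °C; then TsOH·H2O (cat.), toluene, 50 °C
Reagents that add atoms: none
Why: Noyori asymmetric transfer hydrogenation of an aryl alkyl ketone, in which the (R,R)-catalyst should give the (R)-carbinol in the same sense as acetophenone gives (R)-1-phenylethanol, with the acid carried as its triethylammonium salt; acid-catalysed δ-lactonisation then occurs at the acyl carbon and leaves the C–O bond of the new stereocenter intact.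

Step 3
Reactants: 6 (R)-6-(3,5-dimethoxyphenyl)tetrahydro-2H-pyran-2-one
Product: 7 (R)-2-(3,5-dimethoxyphenyl)-3,4-dihydro-2H-pyran-6-yl diphenyl phosphate
Conditions: KN(SiMe3)2, (PhO)2P(O)Cl, HMPA, THF, −78 °C
Reagents that add atoms: diphenyl chlorophosphate, O=P(Cl)(Oc1ccccc1)Oc1ccccc1
Why: O-phosphorylation of the lactone potassium enolate gives the cyclic ketene acetal phosphate, a standard handle for palladium chemistry on lactones; the benzylic C–H at the stereocenter is not acidic and is untouched.

Step 4
Reactants: 7 (R)-2-(3,5-dimethoxyphenyl)-3,4-dihydro-2H-pyran-6-yl diphenyl phosphate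
Product: 8 (R)-2-(3,5-dimethoxyphenyl)-N-methoxy-N-methyl-3,4-dihydro-2H-pyran-6-carboxamide
Conditions: Pd(OAc)2 (5 mol %), Xantphos (6 mol %), CO (1 atm), MeNH(OMe)·HCl, Et3N, DMF, 60 °C
Reagents that add atoms: carbon monoxide, [C-]#[O+]; N,O-dimethylhydroxylamine hydrochloride, CNOC.Cl
Why: Palladium-catalysed aminocarbonylation of a lactone-derived enol phosphate: zerovalent palladium inserts into the C–OP bond, CO inserts, and the acylpalladium is captured by the hydroxylamine; the wide-bite-angle ligand is chosen to limit N–O reduction, and C2 is not allylic so no π-allyl ionisation can occur.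

Step 5
Reactants: 8 (R)-2-(3,5-dimethoxyphenyl)-N-methoxy-N-methyl-3,4-dihydro-2H-pyran-6-carboxamide
Product: 9 (R)-1-[2-(3,5-dimethoxyphenyl)-3,4-dihydro-2H-pyran-6-yl]ethan-1-one
Conditions: MeMgBr, THF, 0 °C; aq. NH4Cl
Reagents that add atoms: methylmagnesium bromide, C[Mg]Br
Why: Weinreb ketone synthesis; the chelated tetrahedral intermediate holds until work-up, so addition stops at the methyl ketone.

Step 6
Reactants: 9 (R)-1-[2-(3,5-dimethoxyphenyl)-3,4-dihydro-2H-pyran-6-yl]ethan-1-one
Product: 11 (R)-2-diazo-1-[2-(3,5-dimethoxyphenyl)-3,4-dihydro-2H-pyran-6-yl]ethan-1-one, via trifluoroacetyl diketone 10 (not isolated)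
Conditions: LiN(SiMe3)2, THF, −78 °C; CF3CO2CH2CF3; aq. NH4Cl; then MsN3, Et3N, H2O, MeCN, rt
Reagents that add atoms: methanesulfonyl azide, CS(=O)(=O)N=[N+]=[N-]; 2,2,2-trifluoroethyl trifluoroacetate, O=C(OCC(F)(F)F)C(F)(F)F (its CF3CO group stays only in intermediate 10)
Why: Detrifluoroacetylative diazo transfer (a Regitz-type transfer with a trifluoroacetyl activating group): kinetic enolisation at the methyl group, C-trifluoroacetylation, then azide transfer with loss of the trifluoroacetyl group; this is the standard route to unsaturated diazomethyl ketones and avoids acid chlorides and diazomethane.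

Step 7
Reactants: 12 ethyl 4-methylpent-3-enoate
Product: 15 triisopropyl[(5-methylhex-4-en-1-yn-1-yl)oxy]silane, via lithium dibromo enolate 13 (not isolated), via lithium ynolate 14 (not isolated)
Conditions: CH2Br2, lithium 2,2,6,6-tetramethylpiperidide, THF, −78 °C; 12; LiN(SiMe3)2, −78 → −20 °C; n-BuLi, −78 °C → rt; i-Pr3SiCl, −78 → 0 °C
Reagents that add atoms: dibromomethane, BrCBr; chlorotriisopropylsilane, CC(C)[Si](Cl)(C(C)C)C(C)C
Why: Kowalski ester homologation stopped at the ynolate: dibromomethyllithium adds to the ester, the dibromo ketone enolate undergoes bromine–lithium exchange and 1,2-shift of the prenyl-bearing carbon to give the ynolate, and the bulky silyl chloride traps it on oxygen.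

Step 8
Reactants: 11 (R)-2-diazo-1-[2-(3,5-dimethoxyphenyl)-3,4-dihydro-2H-pyran-6-yl]ethan-1-one; 15 triisopropyl[(5-methylhex-4-en-1-yn-1-yl)oxy]silane
Product: 20 (2R)-2-(3,5-dimethoxyphenyl)-6-(3-methylbut-2-en-1-yl)-7-[(triisopropylsilyl)oxy]-3,4-dihydro-2H-chromen-5-ol, via vinylketene 16 (not isolated), via vinylcyclobutenone 17 (not isolated), via dienylketene 18 (not isolated), via cyclohexadienone 19 (not isolated)
Conditions: 15 (1.5 equiv), ClCH2CH2Cl, hν (medium-pressure Hg lamp, Pyrex filter, λ > 300 nm), rt; then 80 °C
Reagents that add atoms: none
Why: Photochemical Wolff rearrangement of 11 (loss of N2 and 1,2-shift of the pyranyl vinyl carbon to the former diazo carbon, forming C8–C8a) gives vinylketene 16, whose ketene C=C adds the electron-rich alkyne 15 in a polar [2+2] (C5–C6 and C7–C8) to give 4-vinylcyclobutenone 17. Heating opens 17 by reversible 4π electrocyclic cleavage to dienylketene 18, and the isomer with the ketene and pyranyl groups cis closes ring A by thermal 6π electrocyclisation (C4a–C5); enolisation of cyclohexadienone 19 then gives the phenol. The closest known reaction is the Danheiser benzannulation in its diazoketone form, which with 1-siloxyalkynes gives resorcinol monosilyl ethers; only the ring oxygen on the migrating vinyl group is unusual. Ring A therefore closes by a pericyclic 6π process and not by an ionic cyclisation, and the enol ether C=C of the dihydropyran ends as the C4a–C8a ring fusion. No lasting stereocenter is formed, since the sp3 carbons of 17 and 19 become aromatic, and C2 is a remote spectator under neutral conditions. The selectivity needed is regiochemical and is fixed by polarity: the prenyl-bearing alkyne carbon, remote from oxygen, is the nucleophile and bonds to the ketene carbonyl carbon, so prenyl lands at C6 between the two oxygens and the silyloxy group at C7. Chemoselectivity over the prenyl alkene rests on the far higher reactivity of the siloxyalkyne toward ketenes, and long-wavelength light excites the diazoketone while leaving the 3,5-dimethoxybenzyl ether chromophore dark.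

Step 9
Reactants: 20 (2R)-2-(3,5-dimethoxyphenyl)-6-(3-methylbut-2-en-1-yl)-7-[(triisopropylsilyl)oxy]-3,4-dihydro-2H-chromen-5-ol
Product: 21 (2R)-2-(3,5-dimethoxyphenyl)-6-(3-methylbut-2-en-1-yl)-3,4-dihydro-2H-chromene-5,7-diol
Conditions: Bu4NF, AcOH, THF, 0 °C, under argon
Reagents that add atoms: none
Why: Fluoride cleavage of an aryl silyl ether; acetic acid buffering keeps the resorcinol from standing as an oxidisable phenoxide, and no acid strong enough to cyclise the prenyl group is present.

## Compound list

1 | 1-bromo-3,5-dimethoxybenzene | COc1cc(Br)cc(OC)c1 | starting material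
2 | glutaric anhydride | O=C1CCCC(=O)O1 | starting material
3 | 3,5-dimethoxyphenylmagnesium bromide (not isolated) | COc1cc(OC)cc([Mg]Br)c1 | intermediate
4 | 5-(3,5-dimethoxyphenyl)-5-oxopentanoic acid | COc1cc(OC)cc(C(=O)CCCC(=O)O)c1 | intermediate
5 | (R)-5-(3,5-dimethoxyphenyl)-5-hydroxypentanoic acid (not isolated) | COc1cc(OC)cc([C@H](O)CCCC(=O)O)c1 | intermediate
6 | (R)-6-(3,5-dimethoxyphenyl)tetrahydro-2H-pyran-2-one | COc1cc(OC)cc([C@H]2CCCC(=O)O2)c1 | intermediate
7 | (R)-2-(3,5-dimethoxyphenyl)-3,4-dihydro-2H-pyran-6-yl diphenyl phosphate | COc1cc(OC)cc([C@H]2CCC=C(OP(=O)(Oc3ccccc3)Oc3ccccc3)O2)c1 | intermediate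
8 | (R)-2-(3,5-dimethoxyphenyl)-N-methoxy-N-methyl-3,4-dihydro-2H-pyran-6-carboxamide | COc1cc(OC)cc([C@H]2CCC=C(C(=O)N(C)OC)O2)c1 | intermediate
9 | (R)-1-[2-(3,5-dimethoxyphenyl)-3,4-dihydro-2H-pyran-6-yl]ethan-1-one | COc1cc(OC)cc([C@H]2CCC=C(C(C)=O)O2)c1 | intermediate
10 | (R)-1-[2-(3,5-dimethoxyphenyl)-3,4-dihydro-2H-pyran-6-yl]-4,4,4-trifluorobutane-1,3-dione (not isolated) | COc1cc(OC)cc([C@H]2CCC=C(C(=O)CC(=O)C(F)(F)F)O2)c1 | intermediate
11 | (R)-2-diazo-1-[2-(3,5-dimethoxyphenyl)-3,4-dihydro-2H-pyran-6-yl]ethan-1-one | COc1cc(OC)cc([C@H]2CCC=C(C(=O)C=[N+]=[N-])O2)c1 | intermediate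
12 | ethyl 4-methylpent-3-enoate | CCOC(=O)CC=C(C)C | starting material
13 | lithium 1,1-dibromo-5-methylhexa-1,4-dien-2-olate (not isolated) | CC(C)=CCC([O-])=C(Br)Br.[Li+] | intermediate
14 | lithium 5-methylhex-4-en-1-yn-1-olate (not isolated) | CC(C)=CCC#C[O-].[Li+] | intermediate
15 | triisopropyl[(5-methylhex-4-en-1-yn-1-yl)oxy]silane | CC(C)=CCC#CO[Si](C(C)C)(C(C)C)C(C)C | intermediate
16 | 2-[(2R)-2-(3,5-dimethoxyphenyl)-3,4-dihydro-2H-pyran-6-yl]ethen-1-one, the vinylketene (not isolated) | COc1cc(OC)cc([C@H]2CCC=C(C=C=O)O2)c1 | intermediate
17 | 4-[(2R)-2-(3,5-dimethoxyphenyl)-3,4-dihydro-2H-pyran-6-yl]-2-(3-methylbut-2-en-1-yl)-3-[(triisopropylsilyl)oxy]cyclobut-2-en-1-one, both C4 epimers (not isolated) | COc1cc(OC)cc([C@H]2CCC=C(C3C(=O)C(CC=C(C)C)=C3O[Si](C(C)C)(C(C)C)C(C)C)O2)c1 | intermediate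
18 | (3E)-4-[(2R)-2-(3,5-dimethoxyphenyl)-3,4-dihydro-2H-pyran-6-yl]-2-(3-methylbut-2-en-1-yl)-3-[(triisopropylsilyl)oxy]buta-1,3-dien-1-one, ketene and pyranyl groups cis (not isolated) | COc1cc(OC)cc([C@H]2CCC=C(/C=C(/O[Si](C(C)C)(C(C)C)C(C)C)C(CC=C(C)C)=C=O)O2)c1 | intermediate
19 | (2R)-2-(3,5-dimethoxyphenyl)-6-(3-methylbut-2-en-1-yl)-7-[(triisopropylsilyl)oxy]-2,3,4,4a-tetrahydro-5H-chromen-5-one, both C4a epimers (not isolated) | COc1cc(OC)cc([C@H]2CCC3C(=O)C(CC=C(C)C)=C(O[Si](C(C)C)(C(C)C)C(C)C)C=C3O2)c1 | intermediate
20 | (2R)-2-(3,5-dimethoxyphenyl)-6-(3-methylbut-2-en-1-yl)-7-[(triisopropylsilyl)oxy]-3,4-dihydro-2H-chromen-5-ol | COc1cc(OC)cc([C@H]2CCc3c(cc(O[Si](C(C)C)(C(C)C)C(C)C)c(CC=C(C)C)c3O)O2)c1 | intermediate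
21 | (2R)-2-(3,5-dimethoxyphenyl)-6-(3-methylbut-2-en-1-yl)-3,4-dihydro-2H-chromene-5,7-diol | COc1cc(OC)cc([C@H]2CCc3c(cc(O)c(CC=C(C)C)c3O)O2)c1 | target

## Step count and risk

Total: 9 steps. Longest linear sequence: 8 steps (steps 1–6, 8, 9); the one-step preparation of 15 (step 7) joins at step 8.

**Step 8 (key step).** The photochemical stage is the weak point. The 1,2-shift of an α-alkoxyvinyl group in a cross-conjugated diazoketone is little tested and may be inefficient. Leaking short-wavelength light could heterolyse the 3,5-dimethoxybenzylic C2–O1 bond. If the [2+2] with 15 is slow, the ketene may be consumed by O-acylation of the product phenol or by dimerisation. Any aryl ester formed in this way should revert to the phenol on mild methanolysis before or during step 9.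

The fallback sets out from 7 and 15 and rejoins the route at vinylketene 16, hence at 20. Stille coupling of 7 with tributyl(ethoxyethynyl)stannane (Pd(PPh3)4, LiCl, THF, 60 °C) should give (R)-2-(3,5-dimethoxyphenyl)-6-(ethoxyethynyl)-3,4-dihydro-2H-pyran F1. Slow addition of F1 to excess 15 in toluene at 110–120 °C should release ethene by retro-ene fragmentation and generate 16 thermally, without light or a diazo group. The [2+2], ring opening and 6π closure then follow as in step 8. Slow addition is meant to counter trapping of 16 by its own alkynyl ether precursor.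

**Step 7.** The α-hydrogens of 12 are both allylic and α to the ester. Deprotonation by dibromomethyllithium or the amide base may therefore compete with carbonyl addition, returning ester or its conjugated isomer. Partial C-silylation of the ynolate is a second risk.

The fallback draws on no numbered compound; it replaces 12 and rejoins at ynolate 14. Copper-catalysed coupling of ethynylmagnesium bromide with 1-bromo-3-methylbut-2-ene (CuCl cat., THF) should give 5-methylhex-4-en-1-yne F2. Deprotonation with n-BuLi and oxidation of the lithium acetylide with lithium tert-butyl peroxide (t-BuOOH, LiN(SiMe3)2, THF, −78 → 0 °C) should give 14, which is silylated as in step 7 to 15.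

**Step 4.** Oxidative addition into the C–OP bond may be slow. Palladium hydride species may reduce the N–O bond of the hydroxylamine, and the phosphate may hydrolyse back to lactone 6.

The fallback sets out from 7 and rejoins at 8. Methoxycarbonylation (Pd(PPh3)4, CO, MeOH, Et3N, DMF, 50 °C), the best-documented carbonylation of lactone-derived enol phosphates, should give methyl (R)-2-(3,5-dimethoxyphenyl)-3,4-dihydro-2H-pyran-6-carboxylate F3. Amidation with MeNH(OMe)·HCl and i-PrMgCl (THF, −20 °C) then gives 8 without the hydroxylamine ever meeting palladium.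

**Step 6.** The cross-conjugated enol ether may hydrate or ring-open in the aqueous stages. Enolisation may be diverted to γ-deprotonation at pyran C4 or to self-condensation, and the sulfonyl azide may add to the enol ether.

The fallback sets out from 7, bypasses 8 and 9, and rejoins at 11. Ester F3 (made as above) is saponified (LiOH, THF/H2O) to (R)-2-(3,5-dimethoxyphenyl)-3,4-dihydro-2H-pyran-6-carboxylic acid F4. Activation with i-BuOCOCl and N-methylmorpholine (THF, −15 °C) gives the isobutyl mixed carbonic anhydride F5, which acylates diazomethane (Et2O, 0 °C) to give 11 in an Arndt–Eistert-type diazoketone synthesis. The trisubstituted, donor-substituted alkene should be a poor dipolarophile for diazomethane.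

## Further compounds

F1 | step 8 | (R)-2-(3,5-dimethoxyphenyl)-6-(ethoxyethynyl)-3,4-dihydro-2H-pyran | COc1cc(OC)cc([C@H]2CCC=C(C#COCC)O2)c1
F2 | step 7 | 5-methylhex-4-en-1-yne | CC(C)=CCC#C
F3 | step 4 | methyl (R)-2-(3,5-dimethoxyphenyl)-3,4-dihydro-2H-pyran-6-carboxylate | COc1cc(OC)cc([C@H]2CCC=C(C(=O)OC)O2)c1
F4 | step 6 | (R)-2-(3,5-dimethoxyphenyl)-3,4-dihydro-2H-pyran-6-carboxylic acid | COc1cc(OC)cc([C@H]2CCC=C(C(=O)O)O2)c1
F5 | step 6 | (R)-2-(3,5-dimethoxyphenyl)-3,4-dihydro-2H-pyran-6-carboxylic isobutyl carbonic anhydride | COc1cc(OC)cc([C@H]2CCC=C(C(=O)OC(=O)OCC(C)C)O2)c1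
A1 | alternative 1 | (R)-1-{1-[3,5-bis(methoxymethoxy)-4-(3-methylbut-2-en-1-yl)phenoxy]prop-2-yn-1-yl}-3,5-dimethoxybenzene | COc1cc(OC)cc([C@@H](C#C)Oc2cc(OCOC)c(CC=C(C)C)c(OCOC)c2)c1
A2 | alternative 1 | (R)-5,7-bis(methoxymethoxy)-6-prenyl-2-(3,5-dimethoxyphenyl)-2H-chromene | COc1cc(OC)cc([C@H]2C=Cc3c(cc(OCOC)c(CC=C(C)C)c3OCOC)O2)c1
A3 | alternative 2 | 2-diazo-1-{2-[(3,5-dimethoxybenzyl)oxy]-4,6-bis(tert-butyldimethylsilyloxy)-5-(3-methylbut-2-en-1-yl)phenyl}ethan-1-one | COc1cc(OC)cc(COc2cc(O[Si](C)(C)C(C)(C)C)c(CC=C(C)C)c(O[Si](C)(C)C(C)(C)C)c2C(=O)C=[N+]=[N-])c1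
A4 | alternative 2 | (R)-5,7-bis(tert-butyldimethylsilyloxy)-6-prenyl-3',5'-dimethoxyflavanone | COc1cc(OC)cc([C@H]2CC(=O)c3c(cc(O[Si](C)(C)C(C)(C)C)c(CC=C(C)C)c3O[Si](C)(C)C(C)(C)C)O2)c1
A5 | alternative 3 | 2-(hydroxymethyl)-3,5-bis(methoxymethoxy)-4-(3-methylbut-2-en-1-yl)phenol | OCc1c(O)cc(OCOC)c(CC=C(C)C)c1OCOC
A6 | alternative 3 | 3,5-bis(methoxymethoxy)-4-(3-methylbut-2-en-1-yl)-6-methylidenecyclohexa-2,4-dien-1-one (o-quinone methide) | C=C1C(=O)C=C(OCOC)C(CC=C(C)C)=C1OCOC
A7 | alternative 3 | 3,5-dimethoxystyrene | C=Cc1cc(OC)cc(OC)c1
A8 | alternative 3 | (R)-5,7-bis(methoxymethoxy)-6-prenyl-3',5'-dimethoxyflavan | COc1cc(OC)cc([C@H]2CCc3c(cc(OCOC)c(CC=C(C)C)c3OCOC)O2)c1
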